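Assumption: the SMILES is read as the (2R,3R)-trans-2-aryl-3-(hydroxymethyl)-2,3-dihydro-1,4-benzodioxine, and compounds 1 and 28 are taken to be purchasable.

## Analysis of the target

The target is a flavonol: a 3,5,7-trihydroxy-4H-chromen-4-one (benzo ring A fused to pyranone ring C) whose C2 carries a 1,4-benzodioxane (benzene ring B fused to dioxane ring D). Benzodioxane atoms are given primed locants below: O1′, C2′ (bearing the 4-hydroxy-3-methoxyphenyl ring E), C3′ (bearing the hydroxymethyl group), O4′, C4a′, C5′ to C8′, C8a′. The only stereocenters are C2′ and C3′, both R, with aryl and hydroxymethyl trans (diequatorial). In open-chain terms this is a syn (threo) 1-aryl-1,2-diol. The chromenone sits on C6′, para to O1′ (the oxygen on the aryl-bearing carbon) and meta to O4′. The isomer with the two oxygens exchanged is a different compound, and an undirected catechol annulation would give both. Sensitive features are four acidic hydroxyls, one primary alcohol, a methyl ether that must outlast every deprotection, the benzylic C2′–O1′ aryl ether (ionisable in strong acid, open to hydrogenolysis) and the base- and oxidant-sensitive free flavonol. The hard part is therefore the benzodioxane: its absolute configuration, its trans geometry and the sense of its fusion to ring B. The strategy rests on ring B being a benzene whose adjacent carbons C4a′ and C8a′ carry the two dioxane oxygens, whose C6′ carries carbon and whose C5′, C7′, C8′ carry hydrogen. It is the formal trimer of two O-alkynyl groups and one terminal alkyne, so rings B and D can be closed together from an acyclic, stereodefined diol.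

## Retrosynthetic reasoning

**Target 35 from 34.** All five hydroxyls of 35 are traced back to benzyl ethers in the pentabenzyl flavonol 34. One neutral, reductive operation then frees the polyphenol at the very end and leaves the methyl ether alone.

**Ring C: 34 from 33, and 33 from 27 and 32.** The chromenone O1–C8a bond is cut first, giving diketone 33 with an ortho bromide. The C3–C4 bond is cut next, giving benzyloxymethyl ketone 27 and acid chloride 32. Cutting here keeps the 3-oxygen in place from the start, so no chalcone or flavanone has to be oxidised. The forward reactions are a C-acylation of a ketone enolate and an intramolecular O-arylation.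

**Silicon: 27 from 26.** The C8′–H bond of 27 is traced to a C8′–Si bond in 26. The silyl group has no role in the target; it exists only to steer the ring-forming step and must leave by ipso-protonation.

**Ring B and ring D: 26 from 21 and 25.** Three C–C bonds of ring B are cut: C4a′–C8a′, C5′–C6′ and C7′–C8′. This leaves the bis(ynol ether) 21 and ynone 25. The cut is made here because it converts the regiochemical problem of the benzodioxane (which oxygen sits para to the carbon substituent) into the orientation of one alkyne insertion, which a silyl group on one terminus can direct. It also removes both rings at once. The forward reaction must join the two oxygen-bearing alkyne carbons, take up the ynone with its acyl group meta to silicon, and do so at room temperature.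

**Ynone: 25 from 23, and 23 from 22.** The bond between the carbonyl carbon and the ethynyl carbon is cut. An amide of the Weinreb type (23) is used so that only one acetylide adds; it comes from acid chloride 22.

**Ynol ethers: 21 back to 10 through 19, 17, 14 and 12.** Each O–C(sp) bond is traced to an alcohol through a 1,2-dichlorovinyl ether. The two alkynes must differ (silyl on the benzylic one, hydrogen on the other), and two acetylides cannot be told apart in one flask, so the oxygens are processed one after the other. The benzylic oxygen is functionalised first (12), the second hydroxyl is freed while the first group is still the robust dichlorovinyl ether (14), the first alkyne is then made and silylated (17), and the second is made last and left terminal (19, 21).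

**Diol: 10 from 8, 8 from 7, 7 from 4 and 5, 4 from 1 and 2.** The C1–C2 bond of the diol is cut by an auxiliary-controlled glycolate aldol between imide 4 and aldehyde 5. This one step sets both stereocenters and delivers the two secondary oxygens already differentiated (free benzylic hydroxyl, allyl ether on the neighbour). Reductive removal of the auxiliary and benzylation of the primary hydroxyl lead to 10.

**Acid chloride: 32 from 31, 31 from 30, 30 from 28.** The carboxyl carbon is traced to a formyl group introduced on bromoarene 28, ortho to bromine, which gives the 2-bromo-4,6-dioxygenated pattern needed for ring A.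

## Alternatives that were turned down

**Alternative 1:** ring A by a biomimetic Claisen cyclisation.
- Disconnection: the chromenone C4a–C5 bond, so that ring A is unravelled to the linear trioxo ester A2 (a methyl 3,5,7-trioxonon-8-enoate carrying the MOM-protected benzodioxane on C9).
- Forward key step: base-induced intramolecular Claisen condensation of chain C6 onto the ester carbonyl, then aromatisation to the 2′,4′,6′-trihydroxychalcone A1.
- For: it is biomimetic, needs no preformed trioxygenated arene and no transition metal, and the reaction type is known for poly-β-carbonyl chains.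
- Against: it disconnects the easy half. The benzodioxane, with both stereocenters and its fusion sense, must already be present in A2. A2 is hard to assemble and handle, since the aldol mode of cyclisation, pyrone formation and conjugate addition to the enone all compete. A1 is still two oxidation levels from a flavonol, and oxidative cyclisation of a 2′-hydroxychalcone with a second ortho hydroxyl tends to give aurones in the Algar–Flynn–Oyamada reaction. Removal of the MOM groups needs acid next to the ionisable benzylic ether.
- Comparison: its key reaction is better precedented than the chosen key step, and that point goes to the alternative. In its place the chosen strategy solves the fusion regiochemistry of ring B in its key step, and it reaches the flavonol with the 3-oxygen already present and in fewer steps after the ring-forming event.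

**Alternative 2:** the dioxane closed by an oxidative quinone methide cyclisation.
- Disconnection: the O1′–C2′ bond of ring D.
- Forward key step: two-electron oxidation of the 4-alkyl-2-methoxyphenol in A4 to its para-quinone methide, followed by intramolecular addition of the ring B phenol to give the trans benzodioxane ester A3.
- For: the fusion sense is unambiguous because the other aryl–oxygen bond is made beforehand. The reaction type is known for benzodioxane neolignans. Only one stereocenter has to be bought or made, and the second follows from the preference for the diequatorial ring. No ynol ethers are needed.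
- Against: the trans preference is substrate-controlled and can be incomplete. Free phenols have to be carried through an oxidation that can also attack the electron-rich ring E or couple intermolecularly. A4 needs an enantiopure secondary aryl alkyl ether, whose preparation again requires the two catechol oxygens to be told apart. The ester of A3 must then be converted in several steps into a handle for ring C.
- Comparison: up to the benzodioxane this route is stronger on precedent and probably on robustness. The chosen strategy offers instead both stereocenters from one auxiliary-controlled aldol, with no dependence on the diastereoselectivity of a ring closure, and a benzodioxane that already carries the ketone needed for ring C.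

**Alternative 3:** the hydroxypyranone by enolate acylation and O-arylation.
- Disconnection: the chromenone C3–C4 and O1–C8a bonds.
- Forward key step: the enolate of ketone 27 is C-acylated by acid chloride 32, and the diketone enolate closes ring C by copper-catalysed O-arylation to the pentabenzyl flavonol A5, which is the same compound as 34.
- For: it is convergent, uses known reaction types and installs the 3-oxygen directly.
- Against, as the centre of the plan: it presupposes 27 and says nothing about how a regio- and stereodefined benzodioxane ketone is obtained, which is the real difficulty.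
- Comparison: it is stronger than the chosen key step in precedent. For that reason it is not discarded but used as the end game (steps 17 and 18). The chosen strategy adds the answer to where 27 comes from.

Key step: step 12

## Route

Step 1
Reactants: 1 2-(allyloxy)acetic acid; 2 (S)-4-benzyl-1,3-oxazolidin-2-one
Product: 4 (S)-3-[2-(allyloxy)acetyl]-4-benzyl-1,3-oxazolidin-2-one, via mixed pivalic anhydride 3 (not isolated)
Conditions: t-BuCOCl, Et3N, THF, −20 °C; then 2, LiCl, −20 °C → rt
Reagents that add atoms: none
Why: N-acylation of the oxazolidinone by a mixed anhydride under LiCl/Et3N activation; the auxiliary stereocenter is not involved.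

Step 2
Reactants: 4 (S)-3-[2-(allyloxy)acetyl]-4-benzyl-1,3-oxazolidin-2-one; 5 4-(benzyloxy)-3-methoxybenzaldehyde
Product: 7 (S)-3-[(2S,3R)-2-(allyloxy)-3-[4-(benzyloxy)-3-methoxyphenyl]-3-hydroxypropanoyl]-4-benzyl-1,3-oxazolidin-2-one, via dibutylboron enolate 6 (not isolated)
Conditions: Bu2BOTf, Et3N, CH2Cl2, −78 → 0 °C; then 5, −78 → 0 °C; pH 7 buffer, MeOH, H2O2
Reagents that add atoms: none
Why: Evans syn aldol: the Z boron enolate reacts through a closed chair (Zimmerman–Traxler) transition state and the benzyl group of the auxiliary blocks one enolate face, so the (2S,3R) syn adduct should form; this sets both future dioxane stereocenters and leaves the benzylic hydroxyl as the only free one.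

Step 3
Reactants: 7 (S)-3-[(2S,3R)-2-(allyloxy)-3-[4-(benzyloxy)-3-methoxyphenyl]-3-hydroxypropanoyl]-4-benzyl-1,3-oxazolidin-2-one
Product: 8 (1R,2R)-2-(allyloxy)-1-[4-(benzyloxy)-3-methoxyphenyl]propane-1,3-diol
Conditions: LiBH4, MeOH (1 equiv), THF, 0 °C
Reagents that add atoms: none
Why: Reductive cleavage of the imide gives the primary alcohol and returns the auxiliary; neither stereocenter takes part, and the low temperature disfavours retro-aldol cleavage.

Step 4
Reactants: 8 (1R,2R)-2-(allyloxy)-1-[4-(benzyloxy)-3-methoxyphenyl]propane-1,3-diol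
Product: 10 (1R,2R)-2-(allyloxy)-3-(benzyloxy)-1-[4-(benzyloxy)-3-methoxyphenyl]propan-1-ol, via stannylene acetal 9 (not isolated)
Conditions: Bu2SnO, toluene, reflux (−H2O); then BnBr, Bu4NBr, 90 °C
Reagents that add atoms: benzyl bromide BrCc1ccccc1
Why: Stannylene acetal-mediated O-alkylation of a 1,3-diol occurs at the primary oxygen, so the benzylic hydroxyl stays free for step 5.

Step 5
Reactants: 10 (1R,2R)-2-(allyloxy)-3-(benzyloxy)-1-[4-(benzyloxy)-3-methoxyphenyl]propan-1-ol
Product: 12 1-[(1R,2R)-2-(allyloxy)-3-(benzyloxy)-1-{[(E)-1,2-dichloroethenyl]oxy}propyl]-4-(benzyloxy)-3-methoxybenzene, via potassium alkoxide 11 (not isolated)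
Conditions: KH, THF, 0 °C → rt; then Cl2C=CHCl, −50 °C → rt
Reagents that add atoms: trichloroethylene ClC=C(Cl)Cl
Why: The alkoxide adds to dichloroacetylene formed in situ by dehydrochlorination of trichloroethylene and gives the (E)-1,2-dichlorovinyl ether, a robust masked ynol ether; allyl and benzyl ethers are inert to KH.

Step 6
Reactants: 12 1-[(1R,2R)-2-(allyloxy)-3-(benzyloxy)-1-{[(E)-1,2-dichloroethenyl]oxy}propyl]-4-(benzyloxy)-3-methoxybenzene
Product: 14 (1R,2R)-3-(benzyloxy)-1-[4-(benzyloxy)-3-methoxyphenyl]-1-{[(E)-1,2-dichloroethenyl]oxy}propan-2-ol, via prop-1-enyl ether 13 (not isolated)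
Conditions: [Ir(cod)(PMePh2)2]PF6 (cat., activated with H2), THF, rt; then I2, NaHCO3, THF/H2O, 0 °C
Reagents that add atoms: none
Why: Iridium hydride-catalysed isomerisation of the allyl ether to the prop-1-enyl ether, then iodine-assisted hydrolysis under bicarbonate buffering, frees the C2 hydroxyl; the electron-poor dichlorovinyl ether and the benzyl ethers should not react.

Step 7
Reactants: 14 (1R,2R)-3-(benzyloxy)-1-[4-(benzyloxy)-3-methoxyphenyl]-1-{[(E)-1,2-dichloroethenyl]oxy}propan-2-ol
Product: 17 (1R,2R)-3-(benzyloxy)-1-[4-(benzyloxy)-3-methoxyphenyl]-1-{[(trimethylsilyl)ethynyl]oxy}propan-2-ol, via dilithio alkoxide acetylide 15 (not isolated), via bis-silylated ether 16 (not isolated)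
Conditions: n-BuLi (3.3 equiv), THF, −78 → −40 °C; Me3SiCl, −78 → 0 °C; then K2CO3 (cat.), MeOH, −20 °C
Reagents that add atoms: chlorotrimethylsilane C[Si](C)(C)Cl
Why: Excess n-BuLi deprotonates the hydroxyl and converts the dichlorovinyl ether through the chloroalkyne into the lithium alkynyl ether, which is silylated on carbon. The O-silyl ether formed alongside is removed by brief base-catalysed methanolysis, an alkoxide being a far better leaving group from silicon than an acetylide.

Step 8
Reactants: 17 (1R,2R)-3-(benzyloxy)-1-[4-(benzyloxy)-3-methoxyphenyl]-1-{[(trimethylsilyl)ethynyl]oxy}propan-2-ol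
Product: 19 {[(1R,2R)-3-(benzyloxy)-1-[4-(benzyloxy)-3-methoxyphenyl]-2-{[(E)-1,2-dichloroethenyl]oxy}propoxy]ethynyl}trimethylsilane, via potassium alkoxide 18 (not isolated)
Conditions: KH, THF, −20 °C; then Cl2C=CHCl at once, −50 → 0 °C
Reagents that add atoms: trichloroethylene ClC=C(Cl)Cl
Why: The same alkoxide addition to in situ dichloroacetylene as in step 5, now on the C2 oxygen; working cold and adding the chloroalkene immediately keeps the lifetime of the free alkoxide next to the silylated ynol ether short.

Step 9
Reactants: 19 {[(1R,2R)-3-(benzyloxy)-1-[4-(benzyloxy)-3-methoxyphenyl]-2-{[(E)-1,2-dichloroethenyl]oxy}propoxy]ethynyl}trimethylsilane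
Product: 21 {[(1R,2R)-3-(benzyloxy)-1-[4-(benzyloxy)-3-methoxyphenyl]-2-(ethynyloxy)propoxy]ethynyl}trimethylsilane, via lithium acetylide 20 (not isolated)
Conditions: n-BuLi (2.2 equiv), THF, −78 → −40 °C; then MeOH, −78 °C; cold filtration through Et3N-treated silica, used at once
Reagents that add atoms: none
Why: Dehydrochlorination and chlorine–lithium exchange give the lithium alkynyl ether, which methanol protonates; the C–Si bond of the other alkyne is stable to n-BuLi at low temperature, so the two alkyne termini end up differentiated.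

Step 10
Reactants: 22 (benzyloxy)acetyl chloride
Product: 23 2-(benzyloxy)-N-methoxy-N-methylacetamide
Conditions: MeNHOMe·HCl, Et3N, CH2Cl2, 0 °C → rt
Reagents that add atoms: N,O-dimethylhydroxylamine hydrochloride CNOC.Cl
Why: Acylation of the hydroxylamine gives the Weinreb amide, which allows a single acetylide addition in step 11; direct reaction of the acid chloride with the Grignard reagent would over-add.

Step 11
Reactants: 23 2-(benzyloxy)-N-methoxy-N-methylacetamide
Product: 25 1-(benzyloxy)but-3-yn-2-one, via bromomagnesium hemiaminal 24 (not isolated)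
Conditions: HC≡CMgBr, THF, −78 → 0 °C; inverse quench into cold 1 M HCl
Reagents that add atoms: ethynylmagnesium bromide C#C[Mg]Br
Why: Weinreb ketone synthesis: the chelated tetrahedral adduct prevents a second addition, and the inverse acidic quench protonates the released amine before it can add to the ynone.

Step 12
Reactants: 21 {[(1R,2R)-3-(benzyloxy)-1-[4-(benzyloxy)-3-methoxyphenyl]-2-(ethynyloxy)propoxy]ethynyl}trimethylsilane; 25 1-(benzyloxy)but-3-yn-2-one
Product: 26 2-(benzyloxy)-1-[(2R,3R)-3-[(benzyloxy)methyl]-2-[4-(benzyloxy)-3-methoxyphenyl]-8-(trimethylsilyl)-2,3-dihydro-1,4-benzodioxin-6-yl]ethan-1-one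
Conditions: Cp*RuCl(cod) (5–10 mol %), 25 (3 equiv), ClCH2CH2Cl, rt; 21 added slowly
Reagents that add atoms: none
Why: Proposed new method: the Cp*RuCl fragment (divalent ruthenium) should bind both ynol ether units of 21 and couple them oxidatively through their oxygen-bearing carbons to a ruthenacyclopentadiene, which closes dioxane ring D as a six-membered ring annulated to the metallacycle (new C4a′–C8a′ bond); coordination and insertion of ynone 25 and reductive elimination then close benzene ring B (new C5′–C6′ and C7′–C8′ bonds) as the formal (2+2+2) adduct and free the catalyst. The closest known reaction type is the Cp*RuCl(cod)-catalysed cycloaddition of tethered 1,6- and 1,7-diynes with monoalkynes at room temperature, together with the [Rh(cod)2]BF4/BINAP-catalysed cyclotrimerisation of ethynyl ethers; a diyne whose tether is made of the two ynol ether oxygens of a 1,2-diol has not been used. No stereocenter is formed: C2′ and C3′ are the two carbinol carbons of 21 and are not touched, so the trans relationship is the syn diol configuration carried over. The step needs regioselectivity (acyl group on C6′, meta to silicon and para to O1′); the trimethylsilyl group on the terminus of the benzylic ynol ether should secure it, because this catalyst is expected to place the substituent of a terminal monoalkyne meta to the substituted terminus of an unsymmetrical diyne. It needs chemoselectivity for the cross reaction, which the electronic match of the electron-rich diyne with the electron-poor ynone, the excess of 25 and the slow addition of 21 should provide. It also needs mild conditions, because the benzylic ynol ether rearranges sigmatropically on warming, and this catalyst works at room temperature.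

Step 13
Reactants: 26 2-(benzyloxy)-1-[(2R,3R)-3-[(benzyloxy)methyl]-2-[4-(benzyloxy)-3-methoxyphenyl]-8-(trimethylsilyl)-2,3-dihydro-1,4-benzodioxin-6-yl]ethan-1-one
Product: 27 2-(benzyloxy)-1-[(2R,3R)-3-[(benzyloxy)methyl]-2-[4-(benzyloxy)-3-methoxyphenyl]-2,3-dihydro-1,4-benzodioxin-6-yl]ethan-1-one
Conditions: CF3CO2H, CH2Cl2, 0 °C → rt
Reagents that add atoms: none
Why: Electrophilic ipso-protodesilylation: protonation at C8′ is assisted by the ortho oxygen O1′ and by the β-silyl effect. It is done at the ketone stage because a protonated chromenone would deactivate ring B; the benzyl ethers and the dioxane stereocenters should survive dilute acid at or below room temperature.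

Step 14
Reactants: 28 1,3-bis(benzyloxy)-5-bromobenzene
Product: 30 2-bromo-4,6-bis(benzyloxy)benzaldehyde, via iminium chloride 29 (not isolated)
Conditions: POCl3, DMF, 0 → 80 °C; then H2O, 0 °C → rt
Reagents that add atoms: N,N-dimethylformamide CN(C)C=O; water O
Why: Vilsmeier–Haack formylation of the electron-rich arene at the position ortho to bromine and ortho/para to the two benzyloxy groups; the position between the two benzyloxy groups is more hindered, and any regioisomer is removed by crystallisation or chromatography.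

Step 15
Reactants: 30 2-bromo-4,6-bis(benzyloxy)benzaldehyde
Product: 31 2-bromo-4,6-bis(benzyloxy)benzoic acid
Conditions: NaClO2, NaH2PO4, 2-methylbut-2-ene, t-BuOH/THF/H2O, rt
Reagents that add atoms: sodium chlorite [Na+].[O-]Cl=O
Why: Pinnick oxidation of the aldehyde; the alkene scavenges hypochlorous acid and so protects the electron-rich ring from chlorination.

Step 16
Reactants: 31 2-bromo-4,6-bis(benzyloxy)benzoic acid
Product: 32 2-bromo-4,6-bis(benzyloxy)benzoyl chloride
Conditions: (COCl)2, DMF (cat.), CH2Cl2, 0 °C → rt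
Reagents that add atoms: oxalyl chloride ClC(=O)C(=O)Cl
Why: Standard conversion of the acid into the acid chloride through the chloroiminium catalyst; benzyl ethers are stable under these conditions.

Step 17
Reactants: 27 2-(benzyloxy)-1-[(2R,3R)-3-[(benzyloxy)methyl]-2-[4-(benzyloxy)-3-methoxyphenyl]-2,3-dihydro-1,4-benzodioxin-6-yl]ethan-1-one; 32 2-bromo-4,6-bis(benzyloxy)benzoyl chloride
Product: 33 2-(benzyloxy)-1-[2-bromo-4,6-bis(benzyloxy)phenyl]-3-[(2R,3R)-3-[(benzyloxy)methyl]-2-[4-(benzyloxy)-3-methoxyphenyl]-2,3-dihydro-1,4-benzodioxin-6-yl]propane-1,3-dione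
Conditions: MgBr2·OEt2, i-Pr2NEt, CH2Cl2, rt
Reagents that add atoms: none
Why: Soft enolisation: magnesium chelation of the α-benzyloxy ketone lets a tertiary amine form the enolate, which is C-acylated by the aroyl chloride (Claisen-type acylation). The new central carbon is an enolisable, uncontrolled stereocenter that disappears in step 18.

Step 18
Reactants: 33 2-(benzyloxy)-1-[2-bromo-4,6-bis(benzyloxy)phenyl]-3-[(2R,3R)-3-[(benzyloxy)methyl]-2-[4-(benzyloxy)-3-methoxyphenyl]-2,3-dihydro-1,4-benzodioxin-6-yl]propane-1,3-dione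
Product: 34 3,5,7-tris(benzyloxy)-2-[(2R,3R)-3-[(benzyloxy)methyl]-2-[4-(benzyloxy)-3-methoxyphenyl]-2,3-dihydro-1,4-benzodioxin-6-yl]-4H-chromen-4-one
Conditions: CuI (10 mol %), 1,10-phenanthroline (20 mol %), Cs2CO3, DMF, 90 °C
Reagents that add atoms: none
Why: Ullmann-type intramolecular O-arylation of the diketone enolate with the ortho bromide closes pyranone ring C; only the enol oxygen next to ring B can reach the C–Br carbon in a six-membered ring, so the flavonol skeleton forms with its 3-oxygen already in place.

Step 19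
Reactants: 34 3,5,7-tris(benzyloxy)-2-[(2R,3R)-3-[(benzyloxy)methyl]-2-[4-(benzyloxy)-3-methoxyphenyl]-2,3-dihydro-1,4-benzodioxin-6-yl]-4H-chromen-4-one
Product: 35 3,5,7-trihydroxy-2-[(2R,3R)-2-(4-hydroxy-3-methoxyphenyl)-3-(hydroxymethyl)-2,3-dihydro-1,4-benzodioxin-6-yl]-4H-chromen-4-one
Conditions: H2 (1 atm), Pd/C, THF/MeOH, rt
Reagents that add atoms: none
Why: Hydrogenolysis of the five benzyl ethers; the methyl ether, the chromenone and, at atmospheric pressure, the cyclic benzylic ether of the dioxane are expected to remain.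

## Compound list

1 | 2-(allyloxy)acetic acid | C=CCOCC(=O)O | starting material
2 | (S)-4-benzyl-1,3-oxazolidin-2-one | O=C1OC[C@H](Cc2ccccc2)N1 | starting material
3 | 2-(allyloxy)acetic pivalic anhydride | C=CCOCC(=O)OC(=O)C(C)(C)C | intermediate
4 | (S)-3-[2-(allyloxy)acetyl]-4-benzyl-1,3-oxazolidin-2-one | C=CCOCC(=O)N1C(=O)OC[C@@H]1Cc1ccccc1 | intermediate
5 | 4-(benzyloxy)-3-methoxybenzaldehyde (O-benzylvanillin) | COc1cc(C=O)ccc1OCc1ccccc1 | starting material
6 | dibutylboron (Z)-enolate of 4 | C=CCO/C=C(\OB(CCCC)CCCC)N1C(=O)OC[C@@H]1Cc1ccccc1 | intermediate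
7 | (S)-3-[(2S,3R)-2-(allyloxy)-3-[4-(benzyloxy)-3-methoxyphenyl]-3-hydroxypropanoyl]-4-benzyl-1,3-oxazolidin-2-one | COc1cc([C@@H](O)[C@H](OCC=C)C(=O)N2C(=O)OC[C@@H]2Cc2ccccc2)ccc1OCc1ccccc1 | intermediate
8 | (1R,2R)-2-(allyloxy)-1-[4-(benzyloxy)-3-methoxyphenyl]propane-1,3-diol | COc1cc([C@@H](O)[C@H](OCC=C)CO)ccc1OCc1ccccc1 | intermediate
9 | (4R,5R)-5-(allyloxy)-4-[4-(benzyloxy)-3-methoxyphenyl]-2,2-dibutyl-1,3,2-dioxastanninane | COc1cc([C@H]2O[Sn](CCCC)(CCCC)OC[C@H]2OCC=C)ccc1OCc1ccccc1 | intermediate
10 | (1R,2R)-2-(allyloxy)-3-(benzyloxy)-1-[4-(benzyloxy)-3-methoxyphenyl]propan-1-ol | COc1cc([C@@H](O)[C@H](OCC=C)COCc2ccccc2)ccc1OCc1ccccc1 | intermediate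
11 | potassium (1R,2R)-2-(allyloxy)-3-(benzyloxy)-1-[4-(benzyloxy)-3-methoxyphenyl]propan-1-olate | COc1cc([C@@H]([O-])[C@H](OCC=C)COCc2ccccc2)ccc1OCc1ccccc1.[K+] | intermediate
12 | 1-[(1R,2R)-2-(allyloxy)-3-(benzyloxy)-1-{[(E)-1,2-dichloroethenyl]oxy}propyl]-4-(benzyloxy)-3-methoxybenzene | COc1cc([C@@H](O/C(Cl)=C\Cl)[C@H](OCC=C)COCc2ccccc2)ccc1OCc1ccccc1 | intermediate
13 | 1-[(1R,2R)-3-(benzyloxy)-1-{[(E)-1,2-dichloroethenyl]oxy}-2-{[(E)-prop-1-en-1-yl]oxy}propyl]-4-(benzyloxy)-3-methoxybenzene | COc1cc([C@@H](O/C(Cl)=C\Cl)[C@H](O/C=C/C)COCc2ccccc2)ccc1OCc1ccccc1 | intermediate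
14 | (1R,2R)-3-(benzyloxy)-1-[4-(benzyloxy)-3-methoxyphenyl]-1-{[(E)-1,2-dichloroethenyl]oxy}propan-2-ol | COc1cc([C@@H](O/C(Cl)=C\Cl)[C@H](O)COCc2ccccc2)ccc1OCc1ccccc1 | intermediate
15 | lithium (1R,2R)-3-(benzyloxy)-1-[4-(benzyloxy)-3-methoxyphenyl]-1-[(lithioethynyl)oxy]propan-2-olate | COc1cc([C@@H](OC#C[Li])[C@H](O[Li])COCc2ccccc2)ccc1OCc1ccccc1 | intermediate
16 | {[(1R,2R)-3-(benzyloxy)-1-[4-(benzyloxy)-3-methoxyphenyl]-2-[(trimethylsilyl)oxy]propoxy]ethynyl}trimethylsilane | COc1cc([C@@H](OC#C[Si](C)(C)C)[C@H](O[Si](C)(C)C)COCc2ccccc2)ccc1OCc1ccccc1 | intermediate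
17 | (1R,2R)-3-(benzyloxy)-1-[4-(benzyloxy)-3-methoxyphenyl]-1-{[(trimethylsilyl)ethynyl]oxy}propan-2-ol | COc1cc([C@@H](OC#C[Si](C)(C)C)[C@H](O)COCc2ccccc2)ccc1OCc1ccccc1 | intermediate
18 | potassium (1R,2R)-3-(benzyloxy)-1-[4-(benzyloxy)-3-methoxyphenyl]-1-{[(trimethylsilyl)ethynyl]oxy}propan-2-olate | COc1cc([C@@H](OC#C[Si](C)(C)C)[C@H]([O-])COCc2ccccc2)ccc1OCc1ccccc1.[K+] | intermediate
19 | {[(1R,2R)-3-(benzyloxy)-1-[4-(benzyloxy)-3-methoxyphenyl]-2-{[(E)-1,2-dichloroethenyl]oxy}propoxy]ethynyl}trimethylsilane | COc1cc([C@@H](OC#C[Si](C)(C)C)[C@H](O/C(Cl)=C\Cl)COCc2ccccc2)ccc1OCc1ccccc1 | intermediate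
20 | {[(1R,2R)-3-(benzyloxy)-1-[4-(benzyloxy)-3-methoxyphenyl]-2-[(lithioethynyl)oxy]propoxy]ethynyl}trimethylsilane | COc1cc([C@@H](OC#C[Si](C)(C)C)[C@H](OC#C[Li])COCc2ccccc2)ccc1OCc1ccccc1 | intermediate
21 | {[(1R,2R)-3-(benzyloxy)-1-[4-(benzyloxy)-3-methoxyphenyl]-2-(ethynyloxy)propoxy]ethynyl}trimethylsilane | COc1cc([C@@H](OC#C[Si](C)(C)C)[C@H](OC#C)COCc2ccccc2)ccc1OCc1ccccc1 | intermediate
22 | (benzyloxy)acetyl chloride | O=C(Cl)COCc1ccccc1 | starting material
23 | 2-(benzyloxy)-N-methoxy-N-methylacetamide | CON(C)C(=O)COCc1ccccc1 | intermediate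
24 | bromomagnesium 1-(benzyloxy)-2-[methoxy(methyl)amino]but-3-yn-2-olate | C#CC(O[Mg]Br)(COCc1ccccc1)N(C)OC | intermediate
25 | 1-(benzyloxy)but-3-yn-2-one | C#CC(=O)COCc1ccccc1 | intermediate
26 | 2-(benzyloxy)-1-[(2R,3R)-3-[(benzyloxy)methyl]-2-[4-(benzyloxy)-3-methoxyphenyl]-8-(trimethylsilyl)-2,3-dihydro-1,4-benzodioxin-6-yl]ethan-1-one | COc1cc([C@H]2Oc3c([Si](C)(C)C)cc(C(=O)COCc4ccccc4)cc3O[C@@H]2COCc2ccccc2)ccc1OCc1ccccc1 | intermediate
27 | 2-(benzyloxy)-1-[(2R,3R)-3-[(benzyloxy)methyl]-2-[4-(benzyloxy)-3-methoxyphenyl]-2,3-dihydro-1,4-benzodioxin-6-yl]ethan-1-one | COc1cc([C@H]2Oc3ccc(C(=O)COCc4ccccc4)cc3O[C@@H]2COCc2ccccc2)ccc1OCc1ccccc1 | intermediate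
28 | 1,3-bis(benzyloxy)-5-bromobenzene | Brc1cc(OCc2ccccc2)cc(OCc2ccccc2)c1 | starting material
29 | N-{[2-bromo-4,6-bis(benzyloxy)phenyl]methylidene}-N-methylmethanaminium chloride | C[N+](C)=Cc1c(Br)cc(OCc2ccccc2)cc1OCc1ccccc1.[Cl-] | intermediate
30 | 2-bromo-4,6-bis(benzyloxy)benzaldehyde | O=Cc1c(Br)cc(OCc2ccccc2)cc1OCc1ccccc1 | intermediate
31 | 2-bromo-4,6-bis(benzyloxy)benzoic acid | OC(=O)c1c(Br)cc(OCc2ccccc2)cc1OCc1ccccc1 | intermediate
32 | 2-bromo-4,6-bis(benzyloxy)benzoyl chloride | ClC(=O)c1c(Br)cc(OCc2ccccc2)cc1OCc1ccccc1 | intermediate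
33 | 2-(benzyloxy)-1-[2-bromo-4,6-bis(benzyloxy)phenyl]-3-[(2R,3R)-3-[(benzyloxy)methyl]-2-[4-(benzyloxy)-3-methoxyphenyl]-2,3-dihydro-1,4-benzodioxin-6-yl]propane-1,3-dione (central carbon unassigned, enolisable) | COc1cc([C@H]2Oc3ccc(C(=O)C(OCc4ccccc4)C(=O)c4c(Br)cc(OCc5ccccc5)cc4OCc4ccccc4)cc3O[C@@H]2COCc2ccccc2)ccc1OCc1ccccc1 | intermediate
34 | 3,5,7-tris(benzyloxy)-2-[(2R,3R)-3-[(benzyloxy)methyl]-2-[4-(benzyloxy)-3-methoxyphenyl]-2,3-dihydro-1,4-benzodioxin-6-yl]-4H-chromen-4-one | COc1cc([C@H]2Oc3ccc(-c4oc5cc(OCc6ccccc6)cc(OCc6ccccc6)c5c(=O)c4OCc4ccccc4)cc3O[C@@H]2COCc2ccccc2)ccc1OCc1ccccc1 | intermediate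
35 | 3,5,7-trihydroxy-2-[(2R,3R)-2-(4-hydroxy-3-methoxyphenyl)-3-(hydroxymethyl)-2,3-dihydro-1,4-benzodioxin-6-yl]-4H-chromen-4-one | COc1cc([C@H]2Oc3ccc(-c4oc5cc(O)cc(O)c5c(=O)c4O)cc3O[C@@H]2CO)ccc1O | target

## Step count and least certain steps

Total: 19 steps. Longest linear sequence: 14 steps (steps 1 to 9, 12, 13, 17, 18, 19). The ynone branch has 2 steps (10, 11) and the acid chloride branch 3 steps (14 to 16).

**Step 12 (key step, labelled as a proposed new method).** The most likely failures are these.
- Oligomerisation of the ynone or dimerisation of the diyne may outrun the cross reaction.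
- The ynol ethers may be hydrated or rearranged at the Lewis-acidic metal before oxidative coupling.
- Closure of the six-membered dioxane may be slow, because a four-atom tether couples less readily than a three-atom one.
- Regiocontrol may erode if the ynone inserts next to the silylated carbon.

Fallback by known chemistry, setting out from compound 10 and returning at compound 27:
- The potassium alkoxide of 10, made with KN(SiMe3)2, displaces fluoride from 3-bromo-4-fluorobenzonitrile by nucleophilic aromatic substitution. The nitrile is para to the new oxygen, which fixes the fusion sense. The product is 3-bromo-4-{(1R,2R)-2-(allyloxy)-3-(benzyloxy)-1-[4-(benzyloxy)-3-methoxyphenyl]propoxy}benzonitrile F1.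
- The allyl ether is isomerised with the iridium catalyst of step 6 to the prop-1-enyl ether F2 and hydrolysed with I2/NaHCO3 to 3-bromo-4-{(1R,2R)-3-(benzyloxy)-1-[4-(benzyloxy)-3-methoxyphenyl]-2-hydroxypropoxy}benzonitrile F3.
- Intramolecular palladium-catalysed C–O coupling (Pd(OAc)2, 2-(di-tert-butylphosphino)-1,1′-binaphthyl, Cs2CO3, toluene, 80 °C) closes the dioxane with retention at both carbons, giving (2R,3R)-3-[(benzyloxy)methyl]-2-[4-(benzyloxy)-3-methoxyphenyl]-2,3-dihydro-1,4-benzodioxine-6-carbonitrile F4.
- Addition of (benzyloxy)methyllithium (from tributyl[(benzyloxy)methyl]stannane and n-BuLi) to the nitrile and hydrolysis of the imine gives 27.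

**Step 8.** The potassium alkoxide may attack the neighbouring silylated ynol ether, either at silicon (loss of the regiocontrol group) or at the oxygen-bearing alkyne carbon (five-membered ketene acetal), before it is trapped by dichloroacetylene. Fallback without an alkoxide, from compound 17 to compound 21:
- The hydroxyl is formylated with acetic formic anhydride and pyridine to (1R,2R)-3-(benzyloxy)-1-[4-(benzyloxy)-3-methoxyphenyl]-1-{[(trimethylsilyl)ethynyl]oxy}propan-2-yl formate F5.
- Dibromo-olefination of the formate (CBr4, PPh3, Et3N, CH2Cl2) gives {[(1R,2R)-3-(benzyloxy)-1-[4-(benzyloxy)-3-methoxyphenyl]-2-[(2,2-dibromoethenyl)oxy]propoxy]ethynyl}trimethylsilane F6.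
- n-BuLi (2 equiv) at −78 °C effects bromine–lithium exchange and Fritsch–Buttenberg–Wiechell-type rearrangement to lithium acetylide 20, and methanol gives 21.

**Step 7.** Methanolysis may not discriminate fully between the O–Si and the alkynyl C–Si bond, and methanol may add to the ynol ether under base. Fallback that never exposes a free hydroxyl to the silylation, from compound 12 to compound 17:
- 12 is treated with n-BuLi (2.2 equiv) and Me3SiCl to give {[(1R,2R)-2-(allyloxy)-3-(benzyloxy)-1-[4-(benzyloxy)-3-methoxyphenyl]propoxy]ethynyl}trimethylsilane F7.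
- The iridium catalyst of step 6 isomerises the allyl ether to the prop-1-enyl ether F8.
- Catalytic OsO4 with N-methylmorpholine N-oxide dihydroxylates the enol ether, and the resulting hemiacetal collapses under neutral conditions to 17.

**Step 17.** The doubly ortho-substituted aroyl chloride may react slowly, and acylation on the enolate oxygen or a second acylation of the product may compete. Fallback by aldol and oxidation, from compounds 27 and 30 to compound 33:
- The lithium enolate of 27 (LiN(SiMe3)2, THF, −78 °C) adds to aldehyde 30 to give the β-hydroxy ketone 2-(benzyloxy)-3-[2-bromo-4,6-bis(benzyloxy)phenyl]-1-[(2R,3R)-3-[(benzyloxy)methyl]-2-[4-(benzyloxy)-3-methoxyphenyl]-2,3-dihydro-1,4-benzodioxin-6-yl]-3-hydroxypropan-1-one F9 as a diastereomer mixture.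
- Dess–Martin periodinane oxidises it to 33. This also makes steps 15 and 16 unnecessary.

**Step 19.** Hydrogenolysis may also cleave the benzylic C2′–O1′ bond of the dioxane or stall at partly benzylated stages as the product becomes insoluble. Fallback from compound 34 to compound 35: non-reductive debenzylation with BCl3 and pentamethylbenzene as cation scavenger in CH2Cl2 at −78 °C, stopped before the methyl ether is attacked. It makes no new isolated compound.

## Further compounds

F1 | step 12 | 3-bromo-4-{(1R,2R)-2-(allyloxy)-3-(benzyloxy)-1-[4-(benzyloxy)-3-methoxyphenyl]propoxy}benzonitrile | COc1cc([C@@H](Oc2ccc(C#N)cc2Br)[C@H](OCC=C)COCc2ccccc2)ccc1OCc1ccccc1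
F2 | step 12 | 3-bromo-4-{(1R,2R)-3-(benzyloxy)-1-[4-(benzyloxy)-3-methoxyphenyl]-2-{[(E)-prop-1-en-1-yl]oxy}propoxy}benzonitrile | COc1cc([C@@H](Oc2ccc(C#N)cc2Br)[C@H](O/C=C/C)COCc2ccccc2)ccc1OCc1ccccc1
F3 | step 12 | 3-bromo-4-{(1R,2R)-3-(benzyloxy)-1-[4-(benzyloxy)-3-methoxyphenyl]-2-hydroxypropoxy}benzonitrile | COc1cc([C@@H](Oc2ccc(C#N)cc2Br)[C@H](O)COCc2ccccc2)ccc1OCc1ccccc1
F4 | step 12 | (2R,3R)-3-[(benzyloxy)methyl]-2-[4-(benzyloxy)-3-methoxyphenyl]-2,3-dihydro-1,4-benzodioxine-6-carbonitrile | COc1cc([C@H]2Oc3ccc(C#N)cc3O[C@@H]2COCc2ccccc2)ccc1OCc1ccccc1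
F5 | step 8 | (1R,2R)-3-(benzyloxy)-1-[4-(benzyloxy)-3-methoxyphenyl]-1-{[(trimethylsilyl)ethynyl]oxy}propan-2-yl formate | COc1cc([C@@H](OC#C[Si](C)(C)C)[C@H](OC=O)COCc2ccccc2)ccc1OCc1ccccc1
F6 | step 8 | {[(1R,2R)-3-(benzyloxy)-1-[4-(benzyloxy)-3-methoxyphenyl]-2-[(2,2-dibromoethenyl)oxy]propoxy]ethynyl}trimethylsilane | COc1cc([C@@H](OC#C[Si](C)(C)C)[C@H](OC=C(Br)Br)COCc2ccccc2)ccc1OCc1ccccc1
F7 | step 7 | {[(1R,2R)-2-(allyloxy)-3-(benzyloxy)-1-[4-(benzyloxy)-3-methoxyphenyl]propoxy]ethynyl}trimethylsilane | COc1cc([C@@H](OC#C[Si](C)(C)C)[C@H](OCC=C)COCc2ccccc2)ccc1OCc1ccccc1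
F8 | step 7 | {[(1R,2R)-3-(benzyloxy)-1-[4-(benzyloxy)-3-methoxyphenyl]-2-{[(E)-prop-1-en-1-yl]oxy}propoxy]ethynyl}trimethylsilane | COc1cc([C@@H](OC#C[Si](C)(C)C)[C@H](O/C=C/C)COCc2ccccc2)ccc1OCc1ccccc1
F9 | step 17 | 2-(benzyloxy)-3-[2-bromo-4,6-bis(benzyloxy)phenyl]-1-[(2R,3R)-3-[(benzyloxy)methyl]-2-[4-(benzyloxy)-3-methoxyphenyl]-2,3-dihydro-1,4-benzodioxin-6-yl]-3-hydroxypropan-1-one (diastereomer mixture at the two new carbons) | COc1cc([C@H]2Oc3ccc(C(=O)C(OCc4ccccc4)C(O)c4c(Br)cc(OCc5ccccc5)cc4OCc4ccccc4)cc3O[C@@H]2COCc2ccccc2)ccc1OCc1ccccc1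
F0 | step 19 | none | none
A1 | alternative 1 | (E)-3-[(2R,3R)-2-[3-methoxy-4-(methoxymethoxy)phenyl]-3-[(methoxymethoxy)methyl]-2,3-dihydro-1,4-benzodioxin-6-yl]-1-(2,4,6-trihydroxyphenyl)prop-2-en-1-one | COc1cc([C@H]2Oc3ccc(/C=C/C(=O)c4c(O)cc(O)cc4O)cc3O[C@@H]2COCOC)ccc1OCOC
A2 | alternative 1 | methyl (E)-9-[(2R,3R)-2-[3-methoxy-4-(methoxymethoxy)phenyl]-3-[(methoxymethoxy)methyl]-2,3-dihydro-1,4-benzodioxin-6-yl]-3,5,7-trioxonon-8-enoate | COc1cc([C@H]2Oc3ccc(/C=C/C(=O)CC(=O)CC(=O)CC(=O)OC)cc3O[C@@H]2COCOC)ccc1OCOC
A3 | alternative 2 | methyl (2R,3R)-3-{[(tert-butyldimethylsilyl)oxy]methyl}-2-(4-hydroxy-3-methoxyphenyl)-2,3-dihydro-1,4-benzodioxine-6-carboxylate | COc1cc([C@H]2Oc3ccc(C(=O)OC)cc3O[C@@H]2CO[Si](C)(C)C(C)(C)C)ccc1O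
A4 | alternative 2 | methyl 3-{[(2S)-1-[(tert-butyldimethylsilyl)oxy]-3-(4-hydroxy-3-methoxyphenyl)propan-2-yl]oxy}-4-hydroxybenzoate | COc1cc(C[C@@H](CO[Si](C)(C)C(C)(C)C)Oc2cc(C(=O)OC)ccc2O)ccc1O
A5 | alternative 3 | 3,5,7-tris(benzyloxy)-2-[(2R,3R)-3-[(benzyloxy)methyl]-2-[4-(benzyloxy)-3-methoxyphenyl]-2,3-dihydro-1,4-benzodioxin-6-yl]-4H-chromen-4-one (identical with 34) | COc1cc([C@H]2Oc3ccc(-c4oc5cc(OCc6ccccc6)cc(OCc6ccccc6)c5c(=O)c4OCc4ccccc4)cc3O[C@@H]2COCc2ccccc2)ccc1OCc1ccccc1
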